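**Plan**

1. Atom labels used below: C1 = CH(OBz); C2=C3 (C3 bears the carboxyl carbon C15); C4, C5 = CH2; C6–C7 = oxirane (C7 bears CH3); C8, C9, C10 = CH2; C11 = C(CH3)2. The 11-membered carbocycle is C1–C11.
2. Retrosynthetic cuts, in order: C15 ester O–alkyl (protecting group); C9–C10 (as C9=C10, ring-closing metathesis); oxirane C–O bonds (back to the E-C6=C7 alkene); O–benzoyl; C1–C11 (reverse prenylation of an enal); C2=C3 (Horner–Wadsworth–Emmons); C3–C4 (phosphonate alkylation); C5–C6 and C7–CH3 (carboalumination, ethylene oxide).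
3. Forward: the C4–C9 dienyl chain is built and joined to C3, C2/C1 are added as an enal, the C10–C11 unit is added at C1, the oxirane is installed, and only then is the 11-membered ring closed between C9 and C10. The ring alkene is then saturated and the acid set free.
4. Enabling feature: C10 sits between C9 and the quaternary C11, which is bonded to the oxygenated C1, so C1(O)–C11(CH3)2–C10 is a 1,1-dimethylallyl carbinol with C10 as its vinyl carbon, and C9 is the inner carbon of an allyl group on C7. The ring-cis C2=C3 enoate and the trans C6–C7 oxirane fold the chain so that the two vinyl groups can meet.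
5. Stereochemistry: C1 (R) by reagent control in a Brown allylboration; C6/C7 (R,R) by Shi epoxidation of the E-alkene fixed by syn-carboalumination; C2=C3 geometry from the olefination. No later step touches these.

Key step: step 10

Remark: the C9=C10 geometry of 18 is left open because that bond is saturated in step 11; the acid is carried as its 2-(trimethylsilyl)ethyl ester, which fluoride removes without acid or strong base.

**Route**

Step 1
Reactants: 1 pent-1-en-4-yne
Product: 4 (3E)-4-methylhepta-3,6-dien-1-ol, via alkenylalane 2 (not isolated), via lithium alanate 3 (not isolated)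
Conditions: AlMe3, Cp2ZrCl2 (cat.), CH2Cl2, 0 °C → rt; volatiles removed; n-BuLi, THF–hexane, −30 °C; ethylene oxide, −30 °C → rt; aq. HCl
Reagents that add atoms: trimethylaluminium, C[Al](C)C; ethylene oxide, C1CO1
Why: Zirconium-catalysed syn-methylalumination of the terminal alkyne (Negishi carboalumination) puts CH3 on the internal and Al on the terminal carbon, which fixes the E geometry of the later C6=C7 bond, the isolated alkene is left alone, and the derived alanate opens ethylene oxide with retention at the alkenyl carbon.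

Step 2
Reactants: 4 (3E)-4-methylhepta-3,6-dien-1-ol
Product: 5 (4E)-7-iodo-4-methylhepta-1,4-diene
Conditions: I2, PPh3, imidazole, CH2Cl2, 0 °C → rt
Reagents that add atoms: iodine, II
Why: Appel-type iodination converts the unhindered primary alcohol into the iodide under near-neutral conditions that leave the skipped diene untouched.

Step 3
Reactants: 6 (diethoxyphosphoryl)acetic acid; 7 2-(trimethylsilyl)ethan-1-ol
Product: 8 2-(trimethylsilyl)ethyl (diethoxyphosphoryl)acetate
Conditions: DCC, DMAP (cat.), CH2Cl2, 0 °C → rt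
Reagents that add atoms: none
Why: Steglich esterification (carbodiimide activation, DMAP acyl transfer) joins the acid and the primary alcohol without affecting the phosphonate.

Step 4
Reactants: 8 2-(trimethylsilyl)ethyl (diethoxyphosphoryl)acetate; 5 (4E)-7-iodo-4-methylhepta-1,4-diene
Product: 10 2-(trimethylsilyl)ethyl (5E)-2-(diethoxyphosphoryl)-6-methylnona-5,8-dienoate, via sodium phosphonoacetate 9 (not isolated)
Conditions: NaH, DMF, 0 °C; then 5, 50 °C
Reagents that add atoms: none
Why: The stabilised phosphonoacetate carbanion is C-alkylated by the primary iodide in an SN2 reaction, an excess of 8 keeping dialkylation low.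

Step 5
Reactants: 10 2-(trimethylsilyl)ethyl (5E)-2-(diethoxyphosphoryl)-6-methylnona-5,8-dienoate; 11 2,2-dimethoxyacetaldehyde
Product: 12 2-(trimethylsilyl)ethyl (2E)-4,4-dimethoxy-2-[(3E)-4-methylhepta-3,6-dien-1-yl]but-2-enoate
Conditions: LiCl, DBU, MeCN, 0 °C → rt
Reagents that add atoms: none
Why: Horner–Wadsworth–Emmons olefination under Masamune–Roush conditions should favour the alkene with the ester trans to the acetal carbon, that is the (2E) geometry that later becomes the ring-cis C2=C3 bond, any minor isomer being removed by chromatography.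

Step 6
Reactants: 12 2-(trimethylsilyl)ethyl (2E)-4,4-dimethoxy-2-[(3E)-4-methylhepta-3,6-dien-1-yl]but-2-enoate
Product: 13 2-(trimethylsilyl)ethyl (2E)-2-[(3E)-4-methylhepta-3,6-dien-1-yl]-4-oxobut-2-enoate
Conditions: Amberlyst 15, acetone–H2O, rt
Reagents that add atoms: water, O
Why: Acid-catalysed hydrolysis of the allylic dimethyl acetal is fast under conditions that leave the silylethyl ester and the alkenes intact, and the E-enal is expected to be the more stable isomer.

Step 7
Reactants: 13 2-(trimethylsilyl)ethyl (2E)-2-[(3E)-4-methylhepta-3,6-dien-1-yl]-4-oxobut-2-enoate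
Product: 15 2-(trimethylsilyl)ethyl (2E,4R)-4-hydroxy-5,5-dimethyl-2-[(3E)-4-methylhepta-3,6-dien-1-yl]hepta-2,6-dienoate, via borinate ester 14 (not isolated)
Conditions: (−)-Ipc2BH [from (+)-α-pinene], 3-methylbuta-1,2-diene, THF, −25 °C; then 13, −78 °C; then HOCH2CH2NH2, Et2O, rt
Reagents that add atoms: 3-methylbuta-1,2-diene, CC(C)=C=C
Why: Hydroboration of the allene gives the prenylborane, which adds to the aldehyde through a closed chair transition state with allyl transposition (Brown asymmetric allylboration, reverse prenylation), so that C11 becomes quaternary, C10 becomes a vinyl carbon, and the isopinocampheyl groups derived from (+)-α-pinene direct attack to the Si face of the aldehyde to give (R)-C1.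

Step 8
Reactants: 15 2-(trimethylsilyl)ethyl (2E,4R)-4-hydroxy-5,5-dimethyl-2-[(3E)-4-methylhepta-3,6-dien-1-yl]hepta-2,6-dienoate
Product: 16 2-(trimethylsilyl)ethyl (2E,4R)-4-(benzoyloxy)-5,5-dimethyl-2-[(3E)-4-methylhepta-3,6-dien-1-yl]hepta-2,6-dienoate
Conditions: BzCl, pyridine, DMAP (cat.), CH2Cl2, 0 °C → 35 °C
Reagents that add atoms: benzoyl chloride, O=C(Cl)c1ccccc1
Why: DMAP-catalysed acylation installs the benzoate on the hindered secondary alcohol without any change at C1.

Step 9
Reactants: 16 2-(trimethylsilyl)ethyl (2E,4R)-4-(benzoyloxy)-5,5-dimethyl-2-[(3E)-4-methylhepta-3,6-dien-1-yl]hepta-2,6-dienoate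
Product: 17 2-(trimethylsilyl)ethyl (2E,4R)-4-(benzoyloxy)-5,5-dimethyl-2-{2-[(2R,3R)-3-methyl-3-(prop-2-en-1-yl)oxiran-2-yl]ethyl}hepta-2,6-dienoate
Conditions: D-fructose-derived Shi ketone (0.3 equiv), KHSO5 (as 2KHSO5·KHSO4·K2SO4), K2CO3, Bu4NHSO4 (cat.), Na2B4O7/Na2EDTA buffer, MeCN–CH2(OMe)2–H2O, 0 °C
Reagents that add atoms: potassium peroxymonosulfate, [K+].[O-]S(=O)(=O)OO
Why: Shi asymmetric epoxidation: the chiral dioxirane formed in situ transfers oxygen stereospecifically (spiro transition state) to the only electron-rich trisubstituted alkene, the terminal vinyl groups and the enoate reacting far more slowly, and the ketone derived from D-fructose should give the (R,R)-oxirane from this E-alkene.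

Step 10
Reactants: 17 2-(trimethylsilyl)ethyl (2E,4R)-4-(benzoyloxy)-5,5-dimethyl-2-{2-[(2R,3R)-3-methyl-3-(prop-2-en-1-yl)oxiran-2-yl]ethyl}hepta-2,6-dienoate
Product: 18 2-(trimethylsilyl)ethyl (1R,4E,6R,11R)-6-(benzoyloxy)-7,7,11-trimethyl-12-oxabicyclo[9.1.0]dodeca-4,8-diene-4-carboxylate
Conditions: second-generation Grubbs catalyst RuCl2(=CHPh)(PCy3)(H2IMes) (10–15 mol %), toluene, 1 mM (slow addition of 17), 80 °C, argon purge
Reagents that add atoms: none
Why: The ruthenium benzylidene exchanges first with the unhindered allyl terminus at C9, and the resulting alkylidene adds across the neopentyl vinyl group at C10 ([2+2] cycloaddition, ruthenacyclobutane, cycloreversion), forming the C9=C10 bond and expelling ethylene, whose loss drives the equilibrium. The closest known reaction type is ring-closing olefin metathesis to medium rings and to humulane-type 11-membered carbocycles, including closures at vinyl groups next to quaternary carbons. The 11-membered carbocycle is closed head-to-head between the two terminal vinyl groups with the new double bond endocyclic, while the oxirane ring is carried through unchanged. No stereocentre is created, and the E/Z configuration of the new C9=C10 bond is immaterial because step 11 removes it. The step needs chemoselectivity for the two monosubstituted alkenes, which the substrate secures because its only other alkene is a trisubstituted, electron-poor enoate that ruthenium alkylidenes do not engage; it also needs cyclisation to outrun oligomerisation, which high dilution, the gem-dimethyl group at C11 and the two rigid turn elements (ring-cis C2=C3 enoate, trans C6–C7 oxirane) favour.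

Step 11
Reactants: 18 2-(trimethylsilyl)ethyl (1R,4E,6R,11R)-6-(benzoyloxy)-7,7,11-trimethyl-12-oxabicyclo[9.1.0]dodeca-4,8-diene-4-carboxylate
Product: 19 2-(trimethylsilyl)ethyl (1R,4E,6R,11R)-6-(benzoyloxy)-7,7,11-trimethyl-12-oxabicyclo[9.1.0]dodec-4-ene-4-carboxylate
Conditions: 2-nitrobenzenesulfonylhydrazide (excess), Et3N, CH2Cl2, rt
Reagents that add atoms: none
Why: Diimide, generated in situ, transfers H2 in a concerted syn fashion and should reduce the disubstituted ring alkene much faster than the trisubstituted conjugated C2=C3 bond, while benzoate, oxirane and ester are inert to it.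

Step 12
Reactants: 19 2-(trimethylsilyl)ethyl (1R,4E,6R,11R)-6-(benzoyloxy)-7,7,11-trimethyl-12-oxabicyclo[9.1.0]dodec-4-ene-4-carboxylate
Product: 20 (1R,4E,6R,11R)-6-(benzoyloxy)-7,7,11-trimethyl-12-oxabicyclo[9.1.0]dodec-4-ene-4-carboxylic acid
Conditions: TBAF, THF, 0 °C → rt; cold dilute aq. HCl to pH 4
Reagents that add atoms: none
Why: Fluoride attacks silicon and triggers β-fragmentation of the 2-(trimethylsilyl)ethyl ester to the carboxylate under conditions that the hindered benzoate and the oxirane should survive, and brief mild acidification then gives the acid.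

**Compound list**

1 | pent-1-en-4-yne | C=CCC#C | starting material
2 | dimethyl[(1E)-2-methylpenta-1,4-dien-1-yl]alane | C=CC/C(C)=C/[Al](C)C | intermediate
3 | lithium butyl(dimethyl)[(1E)-2-methylpenta-1,4-dien-1-yl]aluminate | [Li+].C=CC/C(C)=C/[Al-](C)(C)CCCC | intermediate
4 | (3E)-4-methylhepta-3,6-dien-1-ol | C=CC/C(C)=C/CCO | intermediate
5 | (4E)-7-iodo-4-methylhepta-1,4-diene | C=CC/C(C)=C/CCI | intermediate
6 | (diethoxyphosphoryl)acetic acid | CCOP(=O)(CC(=O)O)OCC | starting material
7 | 2-(trimethylsilyl)ethan-1-ol | C[Si](C)(C)CCO | starting material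
8 | 2-(trimethylsilyl)ethyl (diethoxyphosphoryl)acetate | CCOP(=O)(CC(=O)OCC[Si](C)(C)C)OCC | intermediate
9 | sodium 1-(diethoxyphosphoryl)-2-oxo-2-[2-(trimethylsilyl)ethoxy]ethan-1-ide | [Na+].CCOP(=O)(OCC)[CH-]C(=O)OCC[Si](C)(C)C | intermediate
10 | 2-(trimethylsilyl)ethyl (5E)-2-(diethoxyphosphoryl)-6-methylnona-5,8-dienoate | CCOP(=O)(OCC)C(CC/C=C(\C)CC=C)C(=O)OCC[Si](C)(C)C | intermediate
11 | 2,2-dimethoxyacetaldehyde | COC(OC)C=O | starting material
12 | 2-(trimethylsilyl)ethyl (2E)-4,4-dimethoxy-2-[(3E)-4-methylhepta-3,6-dien-1-yl]but-2-enoate | COC(OC)/C=C(\CC/C=C(\C)CC=C)C(=O)OCC[Si](C)(C)C | intermediate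
13 | 2-(trimethylsilyl)ethyl (2E)-2-[(3E)-4-methylhepta-3,6-dien-1-yl]-4-oxobut-2-enoate | O=C/C=C(\CC/C=C(\C)CC=C)C(=O)OCC[Si](C)(C)C | intermediate
14 | 2-(trimethylsilyl)ethyl (2E,4R)-4-[(diisopinocampheylboranyl)oxy]-5,5-dimethyl-2-[(3E)-4-methylhepta-3,6-dien-1-yl]hepta-2,6-dienoate | C=CC(C)(C)[C@H](OB([C@@H]1C[C@@H]2C[C@H]([C@H]1C)C2(C)C)[C@@H]1C[C@@H]2C[C@H]([C@H]1C)C2(C)C)/C=C(\CC/C=C(\C)CC=C)C(=O)OCC[Si](C)(C)C | intermediate
15 | 2-(trimethylsilyl)ethyl (2E,4R)-4-hydroxy-5,5-dimethyl-2-[(3E)-4-methylhepta-3,6-dien-1-yl]hepta-2,6-dienoate | C=CC(C)(C)[C@H](O)/C=C(\CC/C=C(\C)CC=C)C(=O)OCC[Si](C)(C)C | intermediate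
16 | 2-(trimethylsilyl)ethyl (2E,4R)-4-(benzoyloxy)-5,5-dimethyl-2-[(3E)-4-methylhepta-3,6-dien-1-yl]hepta-2,6-dienoate | C=CC(C)(C)[C@H](OC(=O)c1ccccc1)/C=C(\CC/C=C(\C)CC=C)C(=O)OCC[Si](C)(C)C | intermediate
17 | 2-(trimethylsilyl)ethyl (2E,4R)-4-(benzoyloxy)-5,5-dimethyl-2-{2-[(2R,3R)-3-methyl-3-(prop-2-en-1-yl)oxiran-2-yl]ethyl}hepta-2,6-dienoate | C=CC(C)(C)[C@H](OC(=O)c1ccccc1)/C=C(\CC[C@@H]1[C@](CC=C)(C)O1)C(=O)OCC[Si](C)(C)C | intermediate
18 | 2-(trimethylsilyl)ethyl (1R,4E,6R,11R)-6-(benzoyloxy)-7,7,11-trimethyl-12-oxabicyclo[9.1.0]dodeca-4,8-diene-4-carboxylate (C8=C9 geometry not defined) | CC1(C)C=CC[C@@]2(C)O[C@@H]2CC/C(C(=O)OCC[Si](C)(C)C)=C\[C@H]1OC(=O)c1ccccc1 | intermediate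
19 | 2-(trimethylsilyl)ethyl (1R,4E,6R,11R)-6-(benzoyloxy)-7,7,11-trimethyl-12-oxabicyclo[9.1.0]dodec-4-ene-4-carboxylate | CC1(C)CCC[C@@]2(C)O[C@@H]2CC/C(C(=O)OCC[Si](C)(C)C)=C\[C@H]1OC(=O)c1ccccc1 | intermediate
20 | (1R,4E,6R,11R)-6-(benzoyloxy)-7,7,11-trimethyl-12-oxabicyclo[9.1.0]dodec-4-ene-4-carboxylic acid | CC1(C)CCC[C@@]2(C)O[C@@H]2CC/C(C(=O)O)=C\[C@H]1OC(=O)c1ccccc1 | target

**Step count**

Total steps: 12. Longest linear sequence: 11 steps (steps 1, 2 and 4–12, from 1); step 3 is a one-step side branch.

**Steps most likely to fail**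

Step 10. Intermolecular metathesis (oligomerisation) may outrun closure of the strained 11-membered ring, and turnover at the hindered vinyl group next to C11 may be slower than catalyst decomposition. The fallback sets out from 10 and 11 and comes back at 19: the C9–C10 bond is made first, intermolecularly, and the ring is closed at C2=C3 instead.
- Aldehyde 11 is reverse-prenylated as in step 7 to give (2S)-1,1-dimethoxy-3,3-dimethylpent-4-en-2-ol F1. The spatial sense of addition is the same as for 15; the descriptor differs only because the acetal carbon outranks C11.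
- Benzoylation (BzCl, pyridine, DMAP) gives the benzoate acetal F2.
- Cross-metathesis of an excess of F2 with the allyl terminus of phosphonate 10 (second-generation Grubbs catalyst, CH2Cl2, 40 °C) should give the dienyl phosphonate acetal F3.
- Diimide, as in step 11 but with no enoate present, saturates C9=C10 to give the monoene phosphonate acetal F4.
- LiBF4 in wet MeCN unmasks the phosphonate aldehyde F5.
- LiCl and DBU in MeCN at high dilution close the ring by an intramolecular Horner–Wadsworth–Emmons reaction to the macrocyclic dienoate F6.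
- Shi epoxidation of its only electron-rich alkene under the conditions of step 9 returns to 19.

Step 11. The conjugated C2=C3 bond may be reduced in competition, or the hindered ring alkene may be reduced incompletely. The fallback sets out from 18 and comes back at 20: the last two steps are run in the opposite order. Fluoride cleavage of 18 under the conditions of step 12 gives the macrocyclic dienoic acid F7. As its triethylammonium carboxylate the C2=C3 bond is no longer activated by an ester, and diimide, or failing that H2 over RhCl(PPh3)3, which selects by steric access, should reduce only C9=C10 and give 20 directly.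

Step 7. Facial discrimination by the terpene-derived borane may be insufficient with this electron-poor, β,β-disubstituted enal. The fallback sets out from 13 and comes back at 15: C1 is set by ketone reduction instead of by the C–C bond formation. A Barbier reaction of 13 with 1-bromo-3-methylbut-2-ene and indium powder in THF–H2O gives the racemic carbinol F8 with the same reverse-prenyl regiochemistry. Dess–Martin periodinane oxidises it to the enone F9. Corey–Bakshi–Shibata reduction ((S)-2-methyl-oxazaborolidine, catecholborane, toluene, −78 °C), in which the tertiary 1,1-dimethylallyl group is expected to act as the large substituent, should then give (R)-15.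

**Further compounds**

F1 | step 10 | (2S)-1,1-dimethoxy-3,3-dimethylpent-4-en-2-ol | C=CC(C)(C)[C@H](O)C(OC)OC
F2 | step 10 | (2S)-1,1-dimethoxy-3,3-dimethylpent-4-en-2-yl benzoate | C=CC(C)(C)[C@H](OC(=O)c1ccccc1)C(OC)OC
F3 | step 10 | 2-(trimethylsilyl)ethyl (5E,8E,11S)-11-(benzoyloxy)-2-(diethoxyphosphoryl)-12,12-dimethoxy-6,10,10-trimethyldodeca-5,8-dienoate | CCOP(=O)(OCC)C(CC/C=C(\C)C/C=C/C(C)(C)[C@H](OC(=O)c1ccccc1)C(OC)OC)C(=O)OCC[Si](C)(C)C
F4 | step 10 | 2-(trimethylsilyl)ethyl (5E,11S)-11-(benzoyloxy)-2-(diethoxyphosphoryl)-12,12-dimethoxy-6,10,10-trimethyldodec-5-enoate | CCOP(=O)(OCC)C(CC/C=C(\C)CCCC(C)(C)[C@H](OC(=O)c1ccccc1)C(OC)OC)C(=O)OCC[Si](C)(C)C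
F5 | step 10 | 2-(trimethylsilyl)ethyl (5E,11S)-11-(benzoyloxy)-2-(diethoxyphosphoryl)-6,10,10-trimethyl-12-oxododec-5-enoate | CCOP(=O)(OCC)C(CC/C=C(\C)CCCC(C)(C)[C@H](OC(=O)c1ccccc1)C=O)C(=O)OCC[Si](C)(C)C
F6 | step 10 | 2-(trimethylsilyl)ethyl (1E,3R,8E)-3-(benzoyloxy)-4,4,8-trimethylcycloundeca-1,8-diene-1-carboxylate | CC1(C)CCC/C(C)=C/CC/C(C(=O)OCC[Si](C)(C)C)=C\[C@H]1OC(=O)c1ccccc1
F7 | step 11 | (1R,4E,6R,11R)-6-(benzoyloxy)-7,7,11-trimethyl-12-oxabicyclo[9.1.0]dodeca-4,8-diene-4-carboxylic acid | CC1(C)C=CC[C@@]2(C)O[C@@H]2CC/C(C(=O)O)=C\[C@H]1OC(=O)c1ccccc1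
F8 | step 7 | 2-(trimethylsilyl)ethyl (2E)-4-hydroxy-5,5-dimethyl-2-[(3E)-4-methylhepta-3,6-dien-1-yl]hepta-2,6-dienoate (racemate) | C=CC(C)(C)C(O)/C=C(\CC/C=C(\C)CC=C)C(=O)OCC[Si](C)(C)C
F9 | step 7 | 2-(trimethylsilyl)ethyl (2E)-5,5-dimethyl-2-[(3E)-4-methylhepta-3,6-dien-1-yl]-4-oxohepta-2,6-dienoate | C=CC(C)(C)C(=O)/C=C(\CC/C=C(\C)CC=C)C(=O)OCC[Si](C)(C)C
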